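**Retrosynthetic overview**

1. Feature: with the chain numbered C1–C16 from the ring-bound CH2, the route rests on the C9 carbinol. It sits next to the oxygen-bearing C8 centre and carries the E C10=C11 alkene whose C11 methyl is cis to C9, the pattern left by syn methyl–metal addition to a terminal alkyne.
2. Key disconnection: C9–C10 and C11–CH3 are cut together, giving 6-methylhept-5-en-1-yne, Me3Al and a (2R)-2-(methoxymethoxy) aldehyde holding C1–C9 and the arene.
3. The aldehyde comes from enantioselective addition of an alkenylzinc (hydrozirconation of a 2-alkyne) to (tert-butyldimethylsilyloxy)acetaldehyde (C7–C8 bond), then methoxymethylation, desilylation and oxidation.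
4. The 2-alkyne comes from an arylcopper (from 4-methoxy-2-methylphenol) and an allylic bromide cut out of geranyl acetate (terminal alkene cleavage, alkyne homologation, C-methylation).
5. No ring is formed: the only ring is the arene of the phenol, carried as the hydroquinone dimethyl ether and oxidised to the benzoquinone after the key step; the methoxymethyl ether is removed last.

Key step: step 14

Remark: chain atoms are numbered C1–C16 from the ring-bound CH2 throughout; the epoxide and diol of steps 3 and 4 are racemic at a centre that is cleaved, so this has no stereochemical consequence.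

**Route**

Step 1
Reactants: 1 4-methoxy-2-methylphenol
Product: 2 2-bromo-4-methoxy-6-methylphenol
Conditions: NBS, i-Pr2NH (cat.), CH2Cl2, 0 °C
Reagents that add atoms: N-bromosuccinimide, O=C1CCC(=O)N1Br
Why: Amine-catalysed electrophilic aromatic bromination should place bromine ortho to the free phenol, since the para position carries OMe and the other ortho position carries the methyl group.

Step 2
Reactants: 2 2-bromo-4-methoxy-6-methylphenol
Product: 3 1-bromo-2,5-dimethoxy-3-methylbenzene
Conditions: MeI, K2CO3, acetone, reflux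
Reagents that add atoms: iodomethane, CI
Why: Williamson O-methylation of the phenoxide gives the hydroquinone dimethyl ether that survives all organometallic steps.

Step 3
Reactants: 4 geranyl acetate
Product: 5 (2E)-5-(3,3-dimethyloxiran-2-yl)-3-methylpent-2-en-1-yl acetate (6,7-epoxygeranyl acetate, racemic)
Conditions: mCPBA, NaHCO3, CH2Cl2, −10 to 0 °C
Reagents that add atoms: 3-chloroperoxybenzoic acid, OOC(=O)c1cccc(Cl)c1
Why: Prilezhaev epoxidation should go to the remote, more electron-rich alkene because the C2=C3 alkene is deactivated by the allylic acetate.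

Step 4
Reactants: 5 6,7-epoxygeranyl acetate
Product: 7 (4E)-6-acetoxy-4-methylhex-4-enal, via diol 6 (not isolated)
Conditions: H5IO6, THF/H2O, 0 °C
Reagents that add atoms: none
Why: Epoxide hydrolysis followed by periodate glycol cleavage (Malaprade reaction) removes the isopropylidene carbons as acetone and leaves the aldehyde, with the ester and the E alkene untouched.

Step 5
Reactants: 7 (4E)-6-acetoxy-4-methylhex-4-enal
Product: 9 (2E)-3-methylhept-2-en-6-yn-1-ol, via acetoxy alkyne 8 (not isolated)
Conditions: dimethyl (1-diazo-2-oxopropyl)phosphonate, K2CO3, MeOH, 0 °C to rt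
Reagents that add atoms: Ohira–Bestmann reagent, COP(=O)(OC)C(=[N+]=[N-])C(C)=O
Why: Ohira–Bestmann homologation turns the aldehyde into the terminal alkyne, and the same K2CO3/MeOH medium transesterifies the acetate to the free allylic alcohol.

Step 6
Reactants: 9 (2E)-3-methylhept-2-en-6-yn-1-ol
Product: 11 (2E)-3-methyloct-2-en-6-yn-1-ol, via dilithio salt 10 (not isolated)
Conditions: n-BuLi (2.1 equiv), THF, −78 to −20 °C; MeI (1.1 equiv), −78 °C to rt
Reagents that add atoms: iodomethane, CI
Why: Alkylation of the alkoxide–acetylide dianion should occur at carbon, because the lithium acetylide is far more nucleophilic toward MeI than the aggregated lithium alkoxide in THF.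

Step 7
Reactants: 11 (2E)-3-methyloct-2-en-6-yn-1-ol
Product: 12 (2E)-1-bromo-3-methyloct-2-en-6-yne
Conditions: CBr4, PPh3, CH2Cl2, 0 °C
Reagents that add atoms: tetrabromomethane, BrC(Br)(Br)Br
Why: The Appel reaction replaces the primary allylic hydroxyl by SN2 under neutral conditions, so no allylic transposition or loss of E geometry is expected.

Step 8
Reactants: 3 1-bromo-2,5-dimethoxy-3-methylbenzene; 12 (2E)-1-bromo-3-methyloct-2-en-6-yne
Product: 15 1-[(2E)-3-methyloct-2-en-6-yn-1-yl]-2,5-dimethoxy-3-methylbenzene, via aryllithium 13 (not isolated), via arylcopper 14 (not isolated)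
Conditions: 3, n-BuLi, THF, −78 °C; CuBr·SMe2, −78 to −40 °C; then 12, −78 to 0 °C
Reagents that add atoms: none
Why: Bromine–lithium exchange, transmetalation to copper and SN2 allylic substitution should join aryl carbon and C1, since the arylcopper attacks the unhindered primary carbon and not the fully substituted gamma carbon, which keeps the E alkene.

Step 9
Reactants: 15 1-[(2E)-3-methyloct-2-en-6-yn-1-yl]-2,5-dimethoxy-3-methylbenzene; 16 (tert-butyldimethylsilyloxy)acetaldehyde
Product: 19 (2R,3E,7E)-1-[(tert-butyldimethylsilyl)oxy]-9-(2,5-dimethoxy-3-methylphenyl)-3,7-dimethylnona-3,7-dien-2-ol, via alkenylzirconocene 17 (not isolated), via alkenylzinc 18 (not isolated)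
Conditions: Cp2Zr(H)Cl (1.5 equiv), CH2Cl2, rt; solvent exchange to toluene; Me2Zn, −65 °C; (+)-MIB (10 mol%), 16 (excess), −30 to 0 °C
Reagents that add atoms: none
Why: Syn hydrozirconation, equilibrated by the excess hydride so that zirconium sits on the methyl-bearing alkyne carbon (C7), then zirconium-to-zinc transmetalation and amino-alcohol-catalysed asymmetric alkenylzinc addition should form the C7–C8 bond with the E C6=C7 alkene, the (+)-enantiomer of morpholinoisoborneol directing the alkenyl group to the Re face of 16 to set the 2R centre (C8 of the target).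

Step 10
Reactants: 19 (2R)-silyloxy alcohol
Product: 20 (2R,3E,7E)-1-[(tert-butyldimethylsilyl)oxy]-9-(2,5-dimethoxy-3-methylphenyl)-2-(methoxymethoxy)-3,7-dimethylnona-3,7-diene
Conditions: MOMCl, i-Pr2NEt, Bu4NI (cat.), CH2Cl2, 0 °C to rt
Reagents that add atoms: chloromethyl methyl ether, COCCl
Why: Acetal-type O-alkylation under amine base avoids an alkoxide, so the neighbouring silyl ether should not migrate and the carbinol configuration is untouched.

Step 11
Reactants: 20 silyl methoxymethyl bis-ether
Product: 21 (2R,3E,7E)-9-(2,5-dimethoxy-3-methylphenyl)-2-(methoxymethoxy)-3,7-dimethylnona-3,7-dien-1-ol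
Conditions: TBAF, THF, 0 °C
Reagents that add atoms: none
Why: Fluoride-induced desilylation frees the primary alcohol and leaves the acetal and aryl ethers intact.

Step 12
Reactants: 21 primary alcohol
Product: 22 (2R,3E,7E)-9-(2,5-dimethoxy-3-methylphenyl)-2-(methoxymethoxy)-3,7-dimethylnona-3,7-dienal
Conditions: Dess–Martin periodinane, NaHCO3, CH2Cl2, 0 °C; used at once
Reagents that add atoms: none
Why: Dess–Martin oxidation works under buffered, non-basic conditions, which should spare the C8 hydrogen that is both allylic and alpha to the new carbonyl.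

Step 13
Reactants: 23 6-methylhept-5-en-2-one
Product: 25 6-methylhept-5-en-1-yne, via enol phosphate 24 (not isolated)
Conditions: LiN(i-Pr)2, THF, −78 °C; ClP(O)(OEt)2, −78 °C to rt; then LiN(i-Pr)2 (2.3 equiv), −78 °C to rt
Reagents that add atoms: none
Why: Kinetic enolisation on the methyl side, O-phosphorylation and base-induced beta-elimination of the enol phosphate is the standard conversion of a methyl ketone into a terminal alkyne.

Step 14
Reactants: 25 6-methylhept-5-en-1-yne; 26 trimethylaluminium; 22 (2R)-2-(methoxymethoxy) aldehyde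
Product: 28 (2E,6E,8R,9R,10E)-1-(2,5-dimethoxy-3-methylphenyl)-8-(methoxymethoxy)-3,7,11,15-tetramethylhexadeca-2,6,10,14-tetraen-9-ol, via alkenylalane 27 (not isolated)
Conditions: 25, Me3Al (2 equiv), Cp2ZrCl2 (0.2 equiv), CH2Cl2, 0 °C to rt; volatiles and excess Me3Al removed in vacuo; residue in CH2Cl2 added to 22 and MgBr2·OEt2 in CH2Cl2, −78 to −40 °C; aqueous potassium sodium tartrate work-up
Reagents that add atoms: trimethylaluminium, C[Al](C)C
Why: Cp2ZrCl2 and Me3Al form a methylzirconium–aluminium species that adds methyl and metal syn across the terminal alkyne of 25 (Negishi carboalumination), methyl going to the internal carbon C11 and aluminium to C10, so alane 27 already holds the E C10=C11 geometry with the C11 methyl cis to the metal. After unreacted Me3Al is pumped off, the sp2 carbon–aluminium bond of 27 adds to the aldehyde carbon of 22 with retention of alkene geometry, which is the known in situ alkenylalane–aldehyde addition after carboalumination, applied here to an alpha-alkoxy aldehyde held as its MgBr2 chelate. No ring is closed. The new C9 centre is set by 1,2-chelation: the carbonyl oxygen and the proximal oxygen of the C8 methoxymethyl ether bind one magnesium (or aluminium) centre in a five-membered chelate, and the alkenyl group attacks the face opposite the C7 alkenyl substituent (Cram chelate model), which from (8R)-22 should give the syn (8R,9R) product. The step needs methyl-to-internal-carbon regiochemistry in the carbometalation, secured by the terminal alkyne, and chelate face selection, secured by the Lewis-basic acetal oxygen on C8. The labile C8 hydrogen of 22 is protected by using the aldehyde at once, at −78 °C, under non-basic conditions.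

Step 15
Reactants: 28 key-step product
Product: 29 2-[(2E,6E,8R,9R,10E)-9-hydroxy-8-(methoxymethoxy)-3,7,11,15-tetramethylhexadeca-2,6,10,14-tetraen-1-yl]-6-methyl-1,4-benzoquinone
Conditions: (NH4)2Ce(NO3)6 (2.2 equiv), MeCN/H2O, 0 °C, short reaction time
Reagents that add atoms: water, O
Why: Oxidative demethylation of the hydroquinone dimethyl ether by two one-electron transfers to cerium and attack of water on the ring should be much faster at 0 °C than any oxidation of the side-chain alcohol, provided the oxidant charge is kept near two equivalents.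

Step 16
Reactants: 29 quinone methoxymethyl ether
Product: 31 2-[(2E,6E,8R,9R,10E)-8,9-dihydroxy-3,7,11,15-tetramethylhexadeca-2,6,10,14-tetraen-1-yl]-6-methyl-1,4-benzoquinone (CNP0159538.1), via bromomethyl ether 30 (not isolated)
Conditions: Me2BBr (3 equiv), 2,6-di-tert-butyl-4-methylpyridine, CH2Cl2, −78 °C; then THF/aq. NaHCO3, −78 °C to rt
Reagents that add atoms: none
Why: Lewis-acid acetal cleavage, in which boron binds the acetal oxygen and bromide opens it to bromomethyl ether 30 that hydrolyses on the bicarbonate quench, runs at −78 °C without breaking the C8–O or C9–O bonds, so both configurations should be kept and the doubly allylic diol should not ionise.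

**Compound list**

1 | 4-methoxy-2-methylphenol | COc1ccc(O)c(C)c1 | starting material
2 | 2-bromo-4-methoxy-6-methylphenol | COc1cc(C)c(O)c(Br)c1 | intermediate
3 | 1-bromo-2,5-dimethoxy-3-methylbenzene | COc1cc(C)c(OC)c(Br)c1 | intermediate
4 | geranyl acetate | CC(C)=CCC/C(C)=C/COC(C)=O | starting material
5 | (2E)-5-(3,3-dimethyloxiran-2-yl)-3-methylpent-2-en-1-yl acetate (racemic) | CC(=O)OC/C=C(\C)CCC1OC1(C)C | intermediate
6 | (2E)-6,7-dihydroxy-3,7-dimethyloct-2-en-1-yl acetate (racemic, formed in situ) | CC(=O)OC/C=C(\C)CCC(O)C(C)(C)O | intermediate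
7 | (4E)-6-acetoxy-4-methylhex-4-enal | CC(=O)OC/C=C(\C)CCC=O | intermediate
8 | (2E)-3-methylhept-2-en-6-yn-1-yl acetate (formed in situ) | CC(=O)OC/C=C(\C)CCC#C | intermediate
9 | (2E)-3-methylhept-2-en-6-yn-1-ol | OC/C=C(\C)CCC#C | intermediate
10 | dilithium salt of 9 (lithium alkoxide and lithium acetylide, formed in situ) | [Li]OC/C=C(\C)CCC#C[Li] | intermediate
11 | (2E)-3-methyloct-2-en-6-yn-1-ol | OC/C=C(\C)CCC#CC | intermediate
12 | (2E)-1-bromo-3-methyloct-2-en-6-yne | BrC/C=C(\C)CCC#CC | intermediate
13 | (2,5-dimethoxy-3-methylphenyl)lithium (formed in situ) | [Li]c1cc(OC)cc(C)c1OC | intermediate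
14 | (2,5-dimethoxy-3-methylphenyl)copper (formed in situ) | [Cu]c1cc(OC)cc(C)c1OC | intermediate
15 | 1-[(2E)-3-methyloct-2-en-6-yn-1-yl]-2,5-dimethoxy-3-methylbenzene | CC#CCC/C(C)=C/Cc1cc(OC)cc(C)c1OC | intermediate
16 | (tert-butyldimethylsilyloxy)acetaldehyde | CC(C)(C)[Si](C)(C)OCC=O | starting material
17 | chloro[(2E,6E)-8-(2,5-dimethoxy-3-methylphenyl)-6-methylocta-2,6-dien-2-yl]zirconocene (formed in situ) | Cl[Zr](C1C=CC=C1)(C1C=CC=C1)/C(C)=C/CC/C(C)=C/Cc1cc(OC)cc(C)c1OC | intermediate
18 | methyl[(2E,6E)-8-(2,5-dimethoxy-3-methylphenyl)-6-methylocta-2,6-dien-2-yl]zinc (formed in situ) | C[Zn]/C(C)=C/CC/C(C)=C/Cc1cc(OC)cc(C)c1OC | intermediate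
19 | (2R,3E,7E)-1-[(tert-butyldimethylsilyl)oxy]-9-(2,5-dimethoxy-3-methylphenyl)-3,7-dimethylnona-3,7-dien-2-ol | CC(C)(C)[Si](C)(C)OC[C@H](O)/C(C)=C/CC/C(C)=C/Cc1cc(OC)cc(C)c1OC | intermediate
20 | (2R,3E,7E)-1-[(tert-butyldimethylsilyl)oxy]-9-(2,5-dimethoxy-3-methylphenyl)-2-(methoxymethoxy)-3,7-dimethylnona-3,7-diene | CC(C)(C)[Si](C)(C)OC[C@H](OCOC)/C(C)=C/CC/C(C)=C/Cc1cc(OC)cc(C)c1OC | intermediate
21 | (2R,3E,7E)-9-(2,5-dimethoxy-3-methylphenyl)-2-(methoxymethoxy)-3,7-dimethylnona-3,7-dien-1-ol | OC[C@H](OCOC)/C(C)=C/CC/C(C)=C/Cc1cc(OC)cc(C)c1OC | intermediate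
22 | (2R,3E,7E)-9-(2,5-dimethoxy-3-methylphenyl)-2-(methoxymethoxy)-3,7-dimethylnona-3,7-dienal | O=C[C@H](OCOC)/C(C)=C/CC/C(C)=C/Cc1cc(OC)cc(C)c1OC | intermediate
23 | 6-methylhept-5-en-2-one | CC(=O)CCC=C(C)C | starting material
24 | diethyl 6-methylhepta-1,5-dien-2-yl phosphate (formed in situ) | C=C(CCC=C(C)C)OP(=O)(OCC)OCC | intermediate
25 | 6-methylhept-5-en-1-yne | C#CCCC=C(C)C | intermediate
26 | trimethylaluminium | C[Al](C)C | starting material
27 | [(1E)-2,6-dimethylhepta-1,5-dien-1-yl]dimethylalane (formed in situ) | C[Al](C)/C=C(C)/CCC=C(C)C | intermediate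
28 | (2E,6E,8R,9R,10E)-1-(2,5-dimethoxy-3-methylphenyl)-8-(methoxymethoxy)-3,7,11,15-tetramethylhexadeca-2,6,10,14-tetraen-9-ol | CC(C)=CCC/C(C)=C/[C@@H](O)[C@H](OCOC)/C(C)=C/CC/C(C)=C/Cc1cc(OC)cc(C)c1OC | intermediate
29 | 2-[(2E,6E,8R,9R,10E)-9-hydroxy-8-(methoxymethoxy)-3,7,11,15-tetramethylhexadeca-2,6,10,14-tetraen-1-yl]-6-methyl-1,4-benzoquinone | CC(C)=CCC/C(C)=C/[C@@H](O)[C@H](OCOC)/C(C)=C/CC/C(C)=C/CC1=CC(=O)C=C(C)C1=O | intermediate
30 | 8-O-(bromomethyl) 9-O-(dimethylboryl) derivative of the quinone diol (formed in situ) | CC(C)=CCC/C(C)=C/[C@@H](OB(C)C)[C@H](OCBr)/C(C)=C/CC/C(C)=C/CC1=CC(=O)C=C(C)C1=O | intermediate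
31 | 2-[(2E,6E,8R,9R,10E)-8,9-dihydroxy-3,7,11,15-tetramethylhexadeca-2,6,10,14-tetraen-1-yl]-6-methyl-1,4-benzoquinone | CC(C)=CCC/C(C)=C/[C@@H](O)[C@H](O)/C(C)=C/CC/C(C)=C/CC1=CC(=O)C=C(C)C1=O | target

**Step count**

Total: 16 steps. Longest linear sequence: 13 steps from geranyl acetate 4 (steps 3–12, then 14–16).

**Steps most likely to fail**

Step 14. Methyl may transfer from aluminium instead of the alkenyl group, chelation may be incomplete so that facial selectivity at C9 is poor, or C8 may epimerise before addition. The fallback sets out from 25. Carboalumination as in step 14 and iodinolysis of alane 27 (I2, THF, −30 °C) would give (1E)-1-iodo-2,6-dimethylhepta-1,5-diene F1. Iodine–lithium exchange (t-BuLi, Et2O, −78 °C) would give [(1E)-2,6-dimethylhepta-1,5-dien-1-yl]lithium F2, and MgBr2·OEt2 would convert it into [(1E)-2,6-dimethylhepta-1,5-dien-1-yl]magnesium bromide F3. Addition of this reagent to 22 in Et2O/CH2Cl2 at −78 °C is a Grignard addition under Cram chelate control and comes back to the route at 28.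

Step 9. Uncatalysed alkenyl transfer promoted by zirconium or zinc species may outrun the ligand-bound pathway and lower the enantiofacial selectivity, and regiochemical equilibration of the alkenylzirconocene may be incomplete. The fallback sets out from 19 obtained in insufficient enantiomeric purity. Dess–Martin oxidation would give (3E,7E)-1-[(tert-butyldimethylsilyl)oxy]-9-(2,5-dimethoxy-3-methylphenyl)-3,7-dimethylnona-3,7-dien-2-one F4. Corey–Bakshi–Shibata reduction with the (R)-methyl oxazaborolidine and catecholborane at −78 °C, in which the trisubstituted alkenyl group acts as the large substituent, should return the 2R alcohol and so comes back at 19.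

Step 16. The Lewis acid may ionise the doubly allylic C8 and C9 oxygens (allylic transposition, elimination), or the bromomethyl ether may close a methylene acetal across O8 and O9. The fallback sets out from 29. Na2S2O4 in Et2O/H2O would reduce the quinone to 2-[(2E,6E,8R,9R,10E)-9-hydroxy-8-(methoxymethoxy)-3,7,11,15-tetramethylhexadeca-2,6,10,14-tetraen-1-yl]-6-methylbenzene-1,4-diol F5. ZnBr2 and n-PrSH in CH2Cl2 at 0 °C would then remove the methoxymethyl group by thiol capture, which a hydroquinone tolerates and a quinone does not, to give 2-[(2E,6E,8R,9R,10E)-8,9-dihydroxy-3,7,11,15-tetramethylhexadeca-2,6,10,14-tetraen-1-yl]-6-methylbenzene-1,4-diol F6. Oxidation with Ag2O in Et2O comes back to the route at 31.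

**Further compounds**

F1 | step 14 | (1E)-1-iodo-2,6-dimethylhepta-1,5-diene | I/C=C(C)/CCC=C(C)C
F2 | step 14 | [(1E)-2,6-dimethylhepta-1,5-dien-1-yl]lithium | [Li]/C=C(C)/CCC=C(C)C
F3 | step 14 | [(1E)-2,6-dimethylhepta-1,5-dien-1-yl]magnesium bromide | Br[Mg]/C=C(C)/CCC=C(C)C
F4 | step 9 | (3E,7E)-1-[(tert-butyldimethylsilyl)oxy]-9-(2,5-dimethoxy-3-methylphenyl)-3,7-dimethylnona-3,7-dien-2-one | CC(C)(C)[Si](C)(C)OCC(=O)/C(C)=C/CC/C(C)=C/Cc1cc(OC)cc(C)c1OC
F5 | step 16 | 2-[(2E,6E,8R,9R,10E)-9-hydroxy-8-(methoxymethoxy)-3,7,11,15-tetramethylhexadeca-2,6,10,14-tetraen-1-yl]-6-methylbenzene-1,4-diol | CC(C)=CCC/C(C)=C/[C@@H](O)[C@H](OCOC)/C(C)=C/CC/C(C)=C/Cc1cc(O)cc(C)c1O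
F6 | step 16 | 2-[(2E,6E,8R,9R,10E)-8,9-dihydroxy-3,7,11,15-tetramethylhexadeca-2,6,10,14-tetraen-1-yl]-6-methylbenzene-1,4-diol | CC(C)=CCC/C(C)=C/[C@@H](O)[C@H](O)/C(C)=C/CC/C(C)=C/Cc1cc(O)cc(C)c1O
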